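The runs are simulated for an exercise; the scatter is artificial.

Time stops paying in the red flask early: target reads 32% at 50.0 min and 32% at 480 min, a gap inside the scatter of 1.5 percentage points.

| setting | red | amber | flask |
|---|---|---|---|
| starting material | 10 mM | 10 mM | 10 mM |
| second substrate | 8 mM | 8 mM | 8.00 mM |
| free enzyme | 0.18 µM | 0.090 µM | 0.18 µM |
| temperature | 25 °C | 10 °C | 25 °C |
| remark | the very flask that is asked about, followed so far | run made earlier |  |
| time |  |  | 12 h |

| run | time / min | target / % |
|---|---|---|
| red | 50.0 | 32 |
| red | 150 | 33 |
| red | 300 | 31 |
| red | 480 | 32 |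
| amber | 30.0 | 7 |
| amber | 60.0 | 14 |
| amber | 80.0 | 17 |
| amber | 120 | 21 |

(each reading ± 1.5 percentage points)

- Friday's: at 12 h add free enzyme, 50.0% of the amount charged, then wait 25 h
- Sunday's: at 12 h add second substrate, 100% of the amount charged, then wait 25 h
- Tuesday's: at 12 h raise the temperature by 25 K, then wait 25 h
- Monday's: change nothing and wait 25 h more
- Wednesday's: at 12 h take out 90% of the first product then present, then wait 25 h

- the volume of additions can be left aside

* target, in percent of the starting material first charged, at 12 h
* which option adds most target ("none" when 2 percentage points or less is all one gets) (Friday's / Sunday's / Tuesday's / Monday's / Wednesday's / none)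
* target present, in percent of the starting material first charged, after Tuesday's
* target present, in percent of the starting material first charged, after Monday's

1. I take the mean of the red readings, 32.0%, as my value for the red flask at 12 h.

2. Second substrate is the limiting reagent, charged at 8.00 mM, less than the 10 mM of starting material. I write its balance, counting one second substrate per target: the charge equals target formed plus whatever else became of it. The red readings give 0.400 for φ, the capture share: target formed per second substrate charged.

3. Two extremes can be solved in the head. If the enzyme takes every second substrate, φ is 1 and target ends at 80.0%. If something else takes every second substrate first, φ is 0 and no target forms.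

4. The red flask lies between them, and I read it as a race that the enzyme partly lost, which puts 4.80 mM of second substrate outside target by my reckoning.

5. A fresh dose should run the same race, so Sunday's adds φ times the dose, 32 points, more than the margin of 2 points, for 64.0% in the red flask. Monday's, Friday's, Tuesday's and Wednesday's bring no fresh second substrate, so I put their gains at zero and keep 32.0%.

6. The forecast gives 32% at 12 h, Sunday's as the best option, 32% after Tuesday's and 32% after Monday's, in the words “So I treat this as equilibrium, with the enzyme probably still alive”; it differs from me on why the flask stopped, and it says doubling second substrate gives about 45%.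

The red flask gives 33.1% at 12 h, with 33.1% after Tuesday's and 33.1% after Monday's, and Sunday's adds 28 points against my 32 points from φ.

    free enzyme → unfolded enzyme (k = 0.00458 min⁻¹, Ea = 289 kJ mol⁻¹)
    second substrate + loaded enzyme ⇌ second complex (K = 284 M⁻¹, k = 63700 M⁻¹ s⁻¹, Ea = 25.0 kJ mol⁻¹, ΔH = 15.0 kJ mol⁻¹)
    first complex → loaded enzyme + first product (k = 3260 min⁻¹, Ea = 58.0 kJ mol⁻¹)
    starting material ⇌ dormant form (K = 0.880, k = 0.914 min⁻¹, Ea = 83.0 kJ mol⁻¹, ΔH = −25.0 kJ mol⁻¹)
    second substrate → decomposed reagent (k = 0.0533 min⁻¹, Ea = 81.0 kJ mol⁻¹)
    second complex → free enzyme + target (k = 5360 min⁻¹, Ea = 71.0 kJ mol⁻¹)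
    starting material + free enzyme ⇌ first complex (K = 123 M⁻¹, k = 25400 M⁻¹ s⁻¹, Ea = 26.0 kJ mol⁻¹, ΔH = −34.0 kJ mol⁻¹)
    (constants at 25 °C)

At 720 min the red flask holds 0% of its second substrate, with 3.31 mM of target and 4.69 mM of decomposed reagent, together 8.00 mM. In the neighbour flask charged with 2.0 mM of second substrate, φ of 0.400 reckons 8.00% of target, and that flask holds 12.7%, a capture share of 0.635.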